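The cyclopentenone (enone numbering: C1 carbonyl, C2=C3 alkene, C4 acetoxy-bearing quaternary carbon, C5 pentenyl-bearing methine) is cut at C3–C4 and C1–C5. This leaves a three-carbon acryloyl unit (C1–C3) and a two-carbon unit (C4–C5) that is just a ketone carbonyl carbon and its α-carbon; the 1,3-related oxygens on C1 and C4 are the feature exploited. In one operation a Brook-rearrangement-mediated [3+2] annulation joins both bonds: a regiodefined ketone lithium enolate adds to a β-sulfinyl acryloylsilane and the siloxyallyl anion so released closes onto the ketone. The sulfinyl group stabilises the anion, carries the chirality and later leaves to give the enone.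

Key step: step 6

Remark: the size of the facial bias of the sulfinyl group in step 6 is assumed, so enantiopurity rests on chromatographic removal of the diastereomers of 15, and the sense of the bias is not assigned in advance.

Ring atoms in the Why lines use the enone numbering given above.

Step 1
Reactants: 1 methoxyallene (1-methoxypropa-1,2-diene)
Product: 3 tert-butyl(1-methoxypropa-1,2-dien-1-yl)dimethylsilane, via 1-lithio-1-methoxyallene 2 (not isolated)
Conditions: n-BuLi, THF, −78 °C; then TBSCl, −78 °C to rt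
Reagents that add atoms: tert-butyldimethylsilyl chloride, CC(C)(C)[Si](C)(C)Cl
Why: The allenic C–H next to oxygen is the most acidic site, so lithiation followed by electrophilic trapping with the silyl chloride should give the 1-silyl allenyl ether regioselectively.

Step 2
Reactants: 3 tert-butyl(1-methoxypropa-1,2-dien-1-yl)dimethylsilane
Product: 6 (2E)-1-[tert-butyl(dimethyl)silyl]-3-(4-methylbenzenesulfinyl)prop-2-en-1-one, via γ-lithioallene 4 (not isolated), via allenyl sulfoxide 5 (not isolated)
Conditions: n-BuLi, THF, −78 to −40 °C; cannulated into menthyl p-toluenesulfinate (crystalline diastereomer, whichever enantiomer gives (1R,2S,5S)-15), THF, −78 °C; then 5% aq. H2SO4, THF, 0 °C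
Reagents that add atoms: menthyl 4-methylbenzenesulfinate, Cc1ccc(cc1)S(=O)OC1CC(C)CCC1C(C)C; water, O
Why: With C1 blocked by silicon, n-BuLi removes a terminal allenic proton and the γ-lithioallene displaces mentholate from the sulfinate with inversion at sulfur (Andersen-type sulfoxide synthesis, inverse addition to keep the acidic allenyl sulfoxide away from excess base), after which acid hydrolysis of the methyl allenyl ether by protonation at the central carbon should release the thermodynamically preferred (E)-acryloylsilane with the sulfur centre intact.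

Step 3
Reactants: 7 8-bromooctan-1-ol
Product: 8 [(8-bromooctyl)oxy](tert-butyl)dimethylsilane
Conditions: TBSCl, imidazole, CH2Cl2, 0 °C to rt
Reagents that add atoms: tert-butyldimethylsilyl chloride, CC(C)(C)[Si](C)(C)Cl
Why: Standard O-silylation masks the future carboxyl terminus as a silyl ether that tolerates the Grignard, cuprate and MeLi steps ahead.

Step 4
Reactants: 8 [(8-bromooctyl)oxy](tert-butyl)dimethylsilane; 9 N-methoxy-N-methylprop-2-enamide
Product: 11 11-{[tert-butyl(dimethyl)silyl]oxy}undec-1-en-3-one, via Grignard reagent 10 (not isolated)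
Conditions: Mg turnings, THF, rt; then 9, THF, −78 to 0 °C; poured into cold 1 M aq. HCl
Reagents that add atoms: none
Why: Acyl substitution of the Grignard reagent on the N-methoxy-N-methylamide (Weinreb ketone synthesis) stops at the chelated tetrahedral adduct, so the vinyl ketone should be released only on the cold acidic quench and not meet excess nucleophile.

Step 5
Reactants: 11 11-{[tert-butyl(dimethyl)silyl]oxy}undec-1-en-3-one
Product: 12 tert-butyl(dimethyl){[(9Z,12Z)-9-(trimethylsilyloxy)pentadeca-9,12-dien-1-yl]oxy}silane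
Conditions: EtLi (2 equiv), CuI, Et2O, −40 °C; HC≡CH (2 equiv), −50 to −25 °C; then 11, TMSCl, THF, −78 °C; non-acidic work-up
Reagents that add atoms: ethyllithium, [Li]CC; acetylene, C#C; chlorotrimethylsilane, C[Si](C)(C)Cl
Why: Syn-carbocupration of acetylene by Et2CuLi gives the (Z)-butenyl cuprate stereospecifically, and its TMSCl-assisted conjugate addition to the vinyl ketone should install the (Z)-pentenyl chain while trapping the enolate regiospecifically on the pentenyl side as the silyl enol ether (Z enol geometry expected, not critical).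

Step 6
Reactants: 12 tert-butyl(dimethyl){[(9Z,12Z)-9-(trimethylsilyloxy)pentadeca-9,12-dien-1-yl]oxy}silane; 6 (2E)-1-[tert-butyl(dimethyl)silyl]-3-(4-methylbenzenesulfinyl)prop-2-en-1-one
Product: 15 (1R,2S,5S)-3-{[tert-butyl(dimethyl)silyl]oxy}-1-(8-{[tert-butyl(dimethyl)silyl]oxy}octyl)-5-(4-methylbenzenesulfinyl)-2-[(2Z)-pent-2-en-1-yl]cyclopent-3-en-1-yl acetate, via lithium enolate 13 (not isolated), via lithium alkoxide 14 (not isolated)
Conditions: MeLi (0.98 equiv), THF, 0 °C; then 6, −80 to −30 °C; then Ac2O, −30 to 0 °C; chromatographic separation of diastereomers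
Reagents that add atoms: acetic anhydride, CC(=O)OC(C)=O
Why: MeLi cleaves the O–Si bond of 12 to the regiodefined enolate 13, whose carbon adds 1,2 to the acylsilane carbonyl of 6 (bond C1–C5); the α-silyl alkoxide undergoes a 1,2-Brook shift of silicon from carbon to oxygen, and the sulfinyl-stabilised siloxyallyl anion attacks the internal ketone through its sulfinyl-bearing terminus (bond C3–C4) to give alkoxide 14, which Ac2O acetylates in the same flask. The closest known reaction type is the Brook-rearrangement-mediated [3+2] annulation of β-phenylthio and β-trimethylsilyl acryloylsilanes with ketone lithium enolates, of which the β-sulfinyl case is an extension. The ring closes in 5-exo-trig mode (allyl anion terminus onto C=O, oxygen exocyclic), and a vinylcyclopropanolate opening by 1,3-shift would lead to the same ring. C5 is set in the first addition and C4 in the ring closure, where the octyl chain should settle anti to the pentenyl group and the sulfinyl group anti to the chain (lithium bridging sulfinyl and alkoxide oxygens); the sulfur centre is expected to fix the sulfinyl-bearing carbon and through it C4, and it makes every mis-set isomer a separable diastereomer. The step needs 1,2- over conjugate addition (low temperature and the aldehyde-like acylsilane carbonyl), a single enolate regiochemistry (the silyl enol ether of step 5) and Brook shift plus closure ahead of proton transfer (sulfinyl and allyl stabilisation of the carbanion, ketone held close). Acetylating the alkoxide before any ketone is unveiled avoids a free β-hydroxy ketone that could racemise by retro-aldol opening.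

Step 7
Reactants: 15 (1R,2S,5S)-3-{[tert-butyl(dimethyl)silyl]oxy}-1-(8-{[tert-butyl(dimethyl)silyl]oxy}octyl)-5-(4-methylbenzenesulfinyl)-2-[(2Z)-pent-2-en-1-yl]cyclopent-3-en-1-yl acetate
Product: 18 (1S,5S)-1-(8-hydroxyoctyl)-4-oxo-5-[(2Z)-pent-2-en-1-yl]cyclopent-2-en-1-yl acetate, via sulfinyl ketone 16 (not isolated), via enone silyl ether 17 (not isolated)
Conditions: HF·pyridine, pyridine, THF, 0 °C to rt
Reagents that add atoms: none
Why: Fluoride cleaves both silyl groups and the unveiled β-sulfinyl ketone should lose 4-methylbenzenesulfenic acid by thermal syn-elimination (sulfoxide elimination) toward the only available hydrogens at C2, giving the C2=C3 enone under non-basic conditions that spare the tertiary acetate, C5 and the (Z)-alkene, with any C5 epimer from step 6 separable here.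

Step 8
Reactants: 18 (1S,5S)-1-(8-hydroxyoctyl)-4-oxo-5-[(2Z)-pent-2-en-1-yl]cyclopent-2-en-1-yl acetate
Product: 20 8-[(1S,5S)-1-(acetyloxy)-4-oxo-5-[(2Z)-pent-2-en-1-yl]cyclopent-2-en-1-yl]octanoic acid, via aldehyde 19 (not isolated)
Conditions: TEMPO (cat.), PhI(OAc)2, MeCN–H2O, rt
Reagents that add atoms: water, O
Why: Oxoammonium-mediated oxidation (TEMPO/PhI(OAc)2) should take the primary alcohol through the aldehyde hydrate to the acid under mildly acidic conditions, avoiding base-induced loss of acetic acid or epimerisation at C5 and leaving the enone and (Z)-alkene intact.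

Compound list
1 | methoxyallene (1-methoxypropa-1,2-diene) | COC=C=C | starting material
2 | 1-lithio-1-methoxyallene | COC([Li])=C=C | intermediate
3 | tert-butyl(1-methoxypropa-1,2-dien-1-yl)dimethylsilane | COC(=C=C)[Si](C)(C)C(C)(C)C | intermediate
4 | γ-lithioallene (3-lithio derivative of 3) | [Li]C=C=C(OC)[Si](C)(C)C(C)(C)C | intermediate
5 | tert-butyl[1-methoxy-3-(4-methylbenzenesulfinyl)propa-1,2-dien-1-yl]dimethylsilane (axial isomers; hand of the sulfinyl group and parent sulfinate not drawn anywhere) | Cc1ccc(cc1)S(=O)C=C=C(OC)[Si](C)(C)C(C)(C)C | intermediate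
6 | (2E)-1-[tert-butyl(dimethyl)silyl]-3-(4-methylbenzenesulfinyl)prop-2-en-1-one | Cc1ccc(cc1)S(=O)/C=C/C(=O)[Si](C)(C)C(C)(C)C | intermediate
7 | 8-bromooctan-1-ol | OCCCCCCCCBr | starting material
8 | [(8-bromooctyl)oxy](tert-butyl)dimethylsilane | CC(C)(C)[Si](C)(C)OCCCCCCCCBr | intermediate
9 | N-methoxy-N-methylprop-2-enamide | C=CC(=O)N(C)OC | starting material
10 | (8-{[tert-butyl(dimethyl)silyl]oxy}octyl)magnesium bromide | CC(C)(C)[Si](C)(C)OCCCCCCCC[Mg]Br | intermediate
11 | 11-{[tert-butyl(dimethyl)silyl]oxy}undec-1-en-3-one | C=CC(=O)CCCCCCCCO[Si](C)(C)C(C)(C)C | intermediate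
12 | tert-butyl(dimethyl){[(9Z,12Z)-9-(trimethylsilyloxy)pentadeca-9,12-dien-1-yl]oxy}silane | CC/C=C\C/C=C(\O[Si](C)(C)C)CCCCCCCCO[Si](C)(C)C(C)(C)C | intermediate
13 | lithium (9Z,12Z)-1-{[tert-butyl(dimethyl)silyl]oxy}pentadeca-9,12-dien-9-olate | CC/C=C\C/C=C(\[O-])CCCCCCCCO[Si](C)(C)C(C)(C)C.[Li+] | intermediate
14 | lithium (1R,2S,5S)-3-{[tert-butyl(dimethyl)silyl]oxy}-1-(8-{[tert-butyl(dimethyl)silyl]oxy}octyl)-5-(4-methylbenzenesulfinyl)-2-[(2Z)-pent-2-en-1-yl]cyclopent-3-en-1-olate | CC/C=C\C[C@@H]1C(O[Si](C)(C)C(C)(C)C)=C[C@H](S(=O)c2ccc(C)cc2)[C@]1(CCCCCCCCO[Si](C)(C)C(C)(C)C)[O-].[Li+] | intermediate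
15 | (1R,2S,5S)-3-{[tert-butyl(dimethyl)silyl]oxy}-1-(8-{[tert-butyl(dimethyl)silyl]oxy}octyl)-5-(4-methylbenzenesulfinyl)-2-[(2Z)-pent-2-en-1-yl]cyclopent-3-en-1-yl acetate (sulfinyl cis to acetate, octyl chain trans to pentenyl) | CC/C=C\C[C@@H]1C(O[Si](C)(C)C(C)(C)C)=C[C@H](S(=O)c2ccc(C)cc2)[C@]1(CCCCCCCCO[Si](C)(C)C(C)(C)C)OC(C)=O | intermediate
16 | (1R,2S,5S)-1-(8-{[tert-butyl(dimethyl)silyl]oxy}octyl)-5-(4-methylbenzenesulfinyl)-3-oxo-2-[(2Z)-pent-2-en-1-yl]cyclopentyl acetate | CC/C=C\C[C@@H]1C(=O)C[C@H](S(=O)c2ccc(C)cc2)[C@]1(CCCCCCCCO[Si](C)(C)C(C)(C)C)OC(C)=O | intermediate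
17 | (1S,5S)-1-(8-{[tert-butyl(dimethyl)silyl]oxy}octyl)-4-oxo-5-[(2Z)-pent-2-en-1-yl]cyclopent-2-en-1-yl acetate | CC/C=C\C[C@@H]1C(=O)C=C[C@]1(CCCCCCCCO[Si](C)(C)C(C)(C)C)OC(C)=O | intermediate
18 | (1S,5S)-1-(8-hydroxyoctyl)-4-oxo-5-[(2Z)-pent-2-en-1-yl]cyclopent-2-en-1-yl acetate | CC/C=C\C[C@@H]1C(=O)C=C[C@]1(CCCCCCCCO)OC(C)=O | intermediate
19 | (1S,5S)-4-oxo-1-(8-oxooctyl)-5-[(2Z)-pent-2-en-1-yl]cyclopent-2-en-1-yl acetate | CC/C=C\C[C@@H]1C(=O)C=C[C@]1(CCCCCCCC=O)OC(C)=O | intermediate
20 | 8-[(1S,5S)-1-(acetyloxy)-4-oxo-5-[(2Z)-pent-2-en-1-yl]cyclopent-2-en-1-yl]octanoic acid | CC/C=C\C[C@@H]1C(=O)C=C[C@]1(CCCCCCCC(=O)O)OC(C)=O | target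

Total step count: 8. Longest linear sequence: 6 steps (steps 3, 4, 5, 6, 7, 8).

Steps most likely to fail

Step 6. The enolate may add with little facial bias, the C5 centre may form with poor diastereoselectivity, the enolate may attack the sulfinyl-bearing alkene carbon in a conjugate addition–elimination, or the allyl anion may be protonated before ring closure. The fallback uses the established β-phenylthio substrate type in racemic form and sets out from 4 and 13. Lithioallene 4 is quenched with PhSSPh to give the allenyl sulfide F1, and acid hydrolysis gives (2E)-1-[tert-butyl(dimethyl)silyl]-3-(phenylsulfanyl)prop-2-en-1-one F2. Enolate 13 and F2 under the conditions of step 6, with the Ac2O quench, should give the racemic sulfide acetate F3. HF·pyridine should then give the racemic keto alcohol F4, and NaIO4 in aqueous MeOH the sulfoxide F5. On warming, F5 should lose benzenesulfenic acid to give 18 together with its enantiomer F6. The pair is separated by preparative chromatography on a chiral stationary phase, and the route is rejoined at 18.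

Step 2. Proton transfer from the acidic allenyl sulfoxide to unreacted lithioallene, attack of the sulfinate at the α- instead of the γ-terminus, or acid-induced loss of configuration at sulfur during hydrolysis may erode yield or optical purity. The fallback sets out from 4 and puts sulfur in at the sulfide level. Lithioallene 4 is quenched with di-p-tolyl disulfide to give the allenyl sulfide F7, which 5% aq. H2SO4 should hydrolyse to (2E)-1-[tert-butyl(dimethyl)silyl]-3-[(4-methylphenyl)sulfanyl]prop-2-en-1-one F8. Titanium–tartrate-mediated asymmetric sulfoxidation (Ti(OiPr)4, the diethyl tartrate enantiomer that delivers the required sulfoxide, cumene hydroperoxide, CH2Cl2, −20 °C), with recrystallisation if needed, should return the route at 6.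

Step 4. Conjugate addition of the Grignard reagent or of liberated N,O-dimethylhydroxylamine to the vinyl ketone, or polymerisation of the enone during work-up, may consume the product. The fallback sets out from 10, which is added to acrolein (THF, −78 °C) to give 11-{[tert-butyl(dimethyl)silyl]oxy}undec-1-en-3-ol F9. Oxidation of the allylic alcohol with MnO2 in CH2Cl2 should return the route at 11.

Further compounds
F1 | step 6 | tert-butyl[1-methoxy-3-(phenylsulfanyl)propa-1,2-dien-1-yl]dimethylsilane | COC(=C=CSc1ccccc1)[Si](C)(C)C(C)(C)C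
F2 | step 6 | (2E)-1-[tert-butyl(dimethyl)silyl]-3-(phenylsulfanyl)prop-2-en-1-one | CC(C)(C)[Si](C)(C)C(=O)/C=C/Sc1ccccc1
F3 | step 6 | racemic 3-{[tert-butyl(dimethyl)silyl]oxy}-1-(8-{[tert-butyl(dimethyl)silyl]oxy}octyl)-2-[(2Z)-pent-2-en-1-yl]-5-(phenylsulfanyl)cyclopent-3-en-1-yl acetate (relative configuration as in 15, one enantiomer drawn) | CC/C=C\C[C@@H]1C(O[Si](C)(C)C(C)(C)C)=C[C@H](Sc2ccccc2)[C@]1(CCCCCCCCO[Si](C)(C)C(C)(C)C)OC(C)=O
F4 | step 6 | racemic 1-(8-hydroxyoctyl)-3-oxo-2-[(2Z)-pent-2-en-1-yl]-5-(phenylsulfanyl)cyclopentyl acetate (one enantiomer drawn) | CC/C=C\C[C@@H]1C(=O)C[C@H](Sc2ccccc2)[C@]1(CCCCCCCCO)OC(C)=O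
F5 | step 6 | racemic 5-(benzenesulfinyl)-1-(8-hydroxyoctyl)-3-oxo-2-[(2Z)-pent-2-en-1-yl]cyclopentyl acetate (sulfur epimers, one ring enantiomer drawn) | CC/C=C\C[C@@H]1C(=O)C[C@H](S(=O)c2ccccc2)[C@]1(CCCCCCCCO)OC(C)=O
F6 | step 6 | (1R,5R)-1-(8-hydroxyoctyl)-4-oxo-5-[(2Z)-pent-2-en-1-yl]cyclopent-2-en-1-yl acetate (enantiomer of 18) | CC/C=C\C[C@H]1C(=O)C=C[C@@]1(CCCCCCCCO)OC(C)=O
F7 | step 2 | tert-butyl{1-methoxy-3-[(4-methylphenyl)sulfanyl]propa-1,2-dien-1-yl}dimethylsilane | COC(=C=CSc1ccc(C)cc1)[Si](C)(C)C(C)(C)C
F8 | step 2 | (2E)-1-[tert-butyl(dimethyl)silyl]-3-[(4-methylphenyl)sulfanyl]prop-2-en-1-one | CC(C)(C)[Si](C)(C)C(=O)/C=C/Sc1ccc(C)cc1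
F9 | step 4 | 11-{[tert-butyl(dimethyl)silyl]oxy}undec-1-en-3-ol | C=CC(O)CCCCCCCCO[Si](C)(C)C(C)(C)C
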